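## Assumptions

- The target is a chalcone/dehydroprenyl Diels–Alder adduct with a 2R flavanone. All-trans means COAr trans to both neighbouring aryl groups.
- Free phenols are tolerated throughout, with no protecting groups, to keep the route short.
- The chiral-ligand enantiomer is chosen so that the cyclohexene comes out (1R,5S,6R), as numbered in the names below.

## Retrosynthesis

1. The 7-hydroxyflavanone ring is formed last, by oxa-Michael closure of the 2'-hydroxychalcone 11. This sets C2 (R).
2. Chalcone 11 comes from Claisen–Schmidt condensation of adduct aldehyde 10 with resacetophenone 8.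
3. The cyclohexene with three contiguous stereocentres is formed by a chiral Lewis-acid normal-demand Diels–Alder reaction. The diene is the 1-aryl-3-methylbutadiene aldehyde 7 and the dienophile is morachalcone A (9). The "ortho/para" regiochemistry matches the target.
4. Diene 7 comes from Suzuki coupling of iodoaldehyde 3 with the (E)-dienyl-Bpin 6, which is made from isopropenylacetylene. Suzuki coupling is used because a Heck reaction with isoprene on this o-iodophenol would give Larock dihydrobenzofurans. Morachalcone A (9) comes from Claisen–Schmidt condensation of 8 and 1.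

## Route

**Step 1**
- Reactants: 1 (2,4-dihydroxybenzaldehyde); 2 (N-iodosuccinimide)
- Product: 3 (2,4-dihydroxy-5-iodobenzaldehyde)
- Conditions: NIS (1.05 equiv), MeCN, 0 °C → rt, 3 h
- Reagents that add atoms: NIS, O=C1CCC(=O)N1I (adds I)
- Why: Electrophilic aromatic iodination goes to C5, which is para to 2-OH and ortho to 4-OH. C3 is hindered and C6 is deactivated by the CHO. The aldehyde and phenols are untouched.

**Step 2**
- Reactants: 4 (2-methylbut-1-en-3-yne); 5 (pinacolborane)
- Product: 6 ((E)-2-(3-methylbuta-1,3-dien-1-yl)-4,4,5,5-tetramethyl-1,3,2-dioxaborolane)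
- Conditions: HBpin (1.1 equiv), Cp2Zr(H)Cl (5 mol %), CH2Cl2, rt, 12 h
- Reagents that add atoms: HBpin, [H]B1OC(C)(C)C(C)(C)O1 (adds Bpin and H)
- Why: Zr-catalysed hydroboration adds syn across the terminal alkyne only, giving the E-alkenyl boronate and leaving the isopropenyl alkene intact.

**Step 3**
- Reactants: 3; 6
- Product: 7 (2,4-dihydroxy-5-[(E)-3-methylbuta-1,3-dien-1-yl]benzaldehyde)
- Conditions: 6 (1.5 equiv), Pd(dppf)Cl2 (5 mol %), K2CO3 (4 equiv), dioxane/H2O 4:1, BHT, 75 °C, 4 h
- Reagents that add atoms: none (6 is the coupling partner)
- Why: Suzuki–Miyaura coupling retains the E-diene geometry. Excess base covers the two acidic phenols, and transmetalation outcompetes π-allyl/Larock pathways.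

**Step 4**
- Reactants: 8 (2,4-dihydroxyacetophenone); 1
- Product: 9 ((E)-2,4,2',4'-tetrahydroxychalcone, morachalcone A)
- Conditions: 50 % aq. KOH, EtOH, rt, 48 h; then 1 M HCl to pH 3
- Reagents that add atoms: none
- Why: Claisen–Schmidt aldol condensation followed by dehydration gives the thermodynamic E-enone. Bis-phenolate formation suppresses side reactions.

**Step 5**
- Reactants: 7 (diene, 1.0 equiv); 9 (dienophile, 2.0 equiv)
- Product: 10 (5-[(1R,5S,6R)-6-(2,4-dihydroxybenzoyl)-5-(2,4-dihydroxyphenyl)-3-methylcyclohex-2-en-1-yl]-2,4-dihydroxybenzaldehyde)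
- Conditions: 3,3'-Ph2-BINOL (20 mol %) of the handedness that delivers 10, B(OPh)3 (40 mol %), 4 Å MS, toluene, 0 °C → rt, 72 h; separate the exo diastereomer by chromatography
- Reagents that add atoms: none (catalytic)
- Why: This is a chiral boron-Lewis-acid-catalysed normal-demand Diels–Alder reaction. B chelates the 2'-O/C=O of the chalcone, fixing the s-cis enone and blocking one face. The terminal CH2 of the diene bonds to the β-carbon (Ar3) and the aryl-bearing terminus bonds to the α-carbon. The E-enone gives COAr trans to Ar3, and the exo approach of the E-diene gives Ar1 trans to COAr. Excess 9 is used because the aldehyde-bearing diene does not homodimerise.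

**Step 6**
- Reactants: 10; 8
- Product: 11 ((E)-chalcone with the cyclohexene at C5 of the B ring)
- Conditions: 50 % aq. KOH, EtOH, rt, 72 h; cold 1 M HCl quench to pH 3, use crude
- Reagents that add atoms: none
- Why: Claisen–Schmidt condensation at the aldehyde. The aroyl α-stereocentre (C4 of the cyclohexene) is protected from epimerisation because the 2,4-dihydroxybenzoyl group sits as a phenolate, which suppresses enolisation. The isolated alkene is inert.

**Step 7**
- Reactants: 11
- Product: 12 (target)
- Conditions: quinine-derived bifunctional thiourea (20 mol %), CH2Cl2/THF 9:1, rt, 5 d; then prep-HPLC (C18) to remove the 2S epimer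
- Reagents that add atoms: none
- Why: Intramolecular 6-endo oxa-Michael addition of the A-ring 2'-OH onto the enone. The catalyst sets C2 (R) by H-bond activation of the phenol and enone. The distant cyclohexene centres do not bias it, so any 2S epimer is removed by HPLC. The cyclohexene centres are not touched under these mild conditions.

## Checks

- **Structure match:** Steps 5–7 give the cyclohexene Me–C=CH–CH(Ar1)–CH(COAr2)–CH(Ar3)–CH2, with Ar2 and Ar3 both 2,4-dihydroxyphenyl. Ar1 carries the 7-hydroxyflavanone at the position meta to the ring attachment, flanked by OH on one side and H on the other. This matches the target SMILES, and the formula is C35H30O10 (C27H24O8 adduct + C8H8O3 − H2O, then an isomerisation).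
- **Stereocentres:** The three cyclohexene centres are set in Step 5 and are not scrambled in Steps 6–7. C2 of the flavanone is set in Step 7.

## Compound list

| # | Name | SMILES | Role |
|---|---|---|---|
| 1 | 2,4-dihydroxybenzaldehyde | O=Cc1ccc(O)cc1O | starting material |
| 2 | N-iodosuccinimide | O=C1CCC(=O)N1I | starting material |
| 3 | 2,4-dihydroxy-5-iodobenzaldehyde | O=Cc1cc(I)c(O)cc1O | intermediate |
| 4 | 2-methylbut-1-en-3-yne | C=C(C)C#C | starting material |
| 5 | pinacolborane | [H]B1OC(C)(C)C(C)(C)O1 | starting material |
| 6 | (E)-3-methylbuta-1,3-dienyl-Bpin | C=C(C)/C=C/B1OC(C)(C)C(C)(C)O1 | intermediate |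
| 7 | 2,4-dihydroxy-5-[(E)-3-methylbuta-1,3-dienyl]benzaldehyde | O=Cc1cc(/C=C/C(C)=C)c(O)cc1O | intermediate |
| 8 | 2,4-dihydroxyacetophenone | CC(=O)c1ccc(O)cc1O | starting material |
| 9 | (E)-morachalcone A | O=C(/C=C/c1ccc(O)cc1O)c1ccc(O)cc1O | intermediate |
| 10 | Diels–Alder adduct aldehyde (1R,5S,6R) | CC1=C[C@@H](c2cc(C=O)c(O)cc2O)[C@H](C(=O)c2ccc(O)cc2O)[C@@H](c2ccc(O)cc2O)C1 | intermediate |
| 11 | (E)-chalcone of 10 | CC1=C[C@@H](c2cc(/C=C/C(=O)c3ccc(O)cc3O)c(O)cc2O)[C@H](C(=O)c2ccc(O)cc2O)[C@@H](c2ccc(O)cc2O)C1 | intermediate |
| 12 | (2R)-2-{5-[(1R,5S,6R)-6-(2,4-dihydroxybenzoyl)-5-(2,4-dihydroxyphenyl)-3-methylcyclohex-2-en-1-yl]-2,4-dihydroxyphenyl}-7-hydroxychroman-4-one | CC1=C[C@@H](c2cc([C@H]3CC(=O)c4ccc(O)cc4O3)c(O)cc2O)[C@H](C(=O)c2ccc(O)cc2O)[C@@H](c2ccc(O)cc2O)C1 | target |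

## Totals

- Total steps: 7.
- Longest linear sequence: 5 (Steps 1, 3, 5, 6, 7 from compound 1).

## Three steps most likely to fail

1. **Step 5 (asymmetric Diels–Alder).** The exo/endo ratio, ee, and tolerance of free phenols to the boron catalyst are all uncertain. Fallback: protect the non-chelating phenols as MOM ethers (leaving 2'-OH free) and run the Diels–Alder with an achiral Lewis acid. Then isolate the exo adduct and resolve the enantiomers by preparative chiral HPLC, followed by MOM removal.
2. **Step 7 (C2 control).** Catalyst-controlled oxa-Michael addition usually gives only modest ee or dr, and the product epimerises in base. Fallback: cyclise thermodynamically (NaOAc, EtOH, reflux) to a C2 epimer mixture and separate the diastereomers by preparative HPLC, accepting the loss of yield.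
3. **Step 6 (Claisen–Schmidt on hindered aldehyde 10).** Yields may be low, with retro-aldol or epimerisation as side reactions. Fallback: invert the order. Condense 7 with 8 first to give a diene-chalcone, then run the Diels–Alder with excess 9 under slow addition of the diene. Alternatively, protect the phenols as MOM ethers and use an aldol with the pre-formed ketone enolate.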